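## Analysis of the target

The target 15 is a diaryl ether of two pentyl-substituted polyketide arenes. Ring A is the benzo ring of a 1H-isochromen-1-one (isocoumarin) with a pentyl group at C3, a free hydroxyl at C6 and the ether oxygen at C8, peri to the lactone carbonyl C1. Ring B is a benzoic acid with the carboxyl at C1', hydroxyls at C2' and C4', the ether oxygen at C5' and a pentyl group at C6'; only C3' carries hydrogen. There is no stereocentre and no stereogenic double bond, so the difficulty lies in regiochemistry and crowding. Both ether carbons, C8 and C5', are flanked by two substituents, and a direct aryl–oxygen coupling would have to join two such positions. The sensitive groups are the β-resorcylic acid of ring B (decarboxylation on heating or in strong acid), the enol lactone (opened by hydroxide or alkoxide) and the electron-rich resorcinol (oxidised or halogenated at C3'). The plan rests on the segment C4'–C5'–C6' of ring B: C4' is a carbonyl-derived carbon, C6' bears the pentyl chain, and C5' between them can start as the sp3 α-carbon of an α-aryloxy ketone. The crowded C5'–O bond is then made at a non-aromatic carbon, and ring B is assembled around it from open-chain pieces.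

## Retrosynthetic reasoning

**15 ⇒ 14.** The last disconnection removes two O–methyl bonds, the C6 methyl ether and the methyl ester at C1'. Both methyl groups tolerate alkoxide, carbenoid, palladium and π-acid chemistry, and one Lewis-acid dealkylation can cut both. The forward step must spare the diaryl ether and the lactone and must not heat the freed acid.

**14 ⇒ 13.** The lactone bond O2–C3 is cut, which turns the isocoumarin into a methyl benzoate with an ortho hept-1-ynyl group. The lactone would not survive the alkoxide needed to build ring B, whereas the alkynyl ester should. The alkyne also carries C3, C4 and the pentyl chain in one piece. Forward, the ester carbonyl oxygen has to add 6-endo to the alkyne carbon that bears the pentyl chain.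

**13 ⇒ 9 + 10.** Ring B is opened at C1'–C6' and C2'–C3' and taken down one oxidation level. This cut leaves C5' bonded only to oxygen, to the ketone carbon C4' and to the alkene carbon C6', that is, as the α-carbon of enone 9. Malonate 10 supplies C1', C2' and the carboxyl carbon, and the methyl group of 9 becomes C3'. The gain is that the pentasubstituted ring, with both free hydroxyls in place, arises in one operation and no oxygen nucleophile has to attack an aromatic C5'. Forward, 10 must add to the β-carbon of 9, the ring must close through 11 and 12, and 12 must be dehydrogenated without touching the alkyne or the ring A ester.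

**9 ⇒ 7 + 8.** The C=C bond of the enone (future C5'–C6') is cut by an olefination transform. A plain aldol condensation of an aryloxy methyl ketone with 8 is not used, for three reasons. The base would have to choose between two enolisable sides, 8 would condense with itself, and the carbanion next to the ether oxygen lies five atoms from the ring A ester carbonyl and would close on it. The phosphonate in 7 fixes where the carbanion forms, stabilises it too much for attack on the ester and allows a weak amine base. The most crowded C–C bond of ring B, C5'–C6', is thereby made in the open chain before the ring exists.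

**7 ⇒ 5 + 6.** The bond between the ether oxygen and the future C5' is cut. Forward, the phenol O–H of 5 inserts into a metal carbenoid derived from diazo compound 6. This forms the hindered ether bond at an sp3 carbon under neutral conditions, so the ortho ester is never exposed to a free enolate, and it delivers the phosphonate for the next step at the same time.

**5 ⇒ 3 + 4.** The aryl–alkynyl bond is cut (Sonogashira transform). The triflate of 3 sits ortho to the ester and is activated for oxidative addition, and alkyne 4 brings in all carbons of the future C3/C4/pentyl unit.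

**3 ⇒ 2 ⇒ 1.** The two ortho hydroxyls of 2 are equivalent, so a single triflation turns one into the coupling site and leaves the other as the future ether oxygen. 2 comes from 1 by methylation of the only hydroxyl that is not hydrogen-bonded to the ester.

## Alternatives that were turned down

**Alternative 1: ring A by cycloaddition to a fused bis-pyranone.**
- Disconnection: ring A is cut at C6–C7 and C5–C4a, with the pyranone ring already present in the fused bis-pyranone A2, methyl 5-[(2,5-dioxo-7-pentyl-2H,5H-pyrano[4,3-b]pyran-4-yl)oxy]-2,4-dimethoxy-6-pentylbenzoate.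
- Forward key step: the ketene acetal A3 (1,1-dimethoxyethene) would add across C3 and C8a of A2. Decarboxylation and loss of one methoxy group as its alcohol would aromatise ring A and give the isocoumarin A1, methyl 2,4-dimethoxy-5-[(6-methoxy-1-oxo-3-pentyl-1H-isochromen-8-yl)oxy]-6-pentylbenzoate.
- For: the polarisation of the pyranone fixes the regiochemistry, with the nucleophilic CH2 of A3 bonding to the doubly activated C8a. Ring A and the lactone appear together, and no alkyne or late cycloisomerisation is needed. The ether bond to ring A would be made by addition–elimination of a phenoxide on a 4-substituted pyranone, an easy C–O bond. On these points it is as strong as or stronger than the chosen route.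
- Against: that phenoxide is the fully substituted ring B phenol A4 (methyl 5-hydroxy-2,4-dimethoxy-6-pentylbenzoate), so the real problem of the target, a pentasubstituted ring B with oxygen at C5', is moved into a separate synthesis of several steps. The aryloxy group at C4 of A2 is a donor on the diene and a vinylogous leaving group, so A3 may displace it instead of cycloadding. A1 carries three methyl ethers and an ester, two of the ethers ortho and para to the carboxyl, so the end game is heavier.
- Comparison: the chosen route offers ring B with free hydroxyls directly from open-chain pieces, and a shorter sequence overall.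

**Alternative 2: ring B by cycloaddition of a bis(silyloxy)diene with an alkynoate.**
- Disconnection: ring B is cut at C5'–C6' and C1'–C2'.
- Forward key step: the diene A6, 8-{[4-methoxy-2,4-bis(trimethylsilyloxy)buta-1,3-dien-1-yl]oxy}-6-methoxy-3-pentyl-1H-isochromen-1-one, and the alkynoate A7 (methyl oct-2-ynoate) would combine by (4+2) cycloaddition. Loss of the alkoxy group and desilylation on acidic work-up would give A5, methyl 2,4-dihydroxy-5-[(6-methoxy-1-oxo-3-pentyl-1H-isochromen-8-yl)oxy]-6-pentylbenzoate, which is identical with compound 14.
- For: ring B arrives aromatic with no oxidation step, and the isocoumarin is already in place, so it would reach 14 in fewer operations after the coupling. On the oxidation point it is stronger than the chosen route, which must use an oxidant next to an alkyne and a resorcinol.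
- Against: the bond C5'–C6' would be made in the intermolecular, rate-limiting step between the diene terminus that carries the aryloxy group and the alkyne carbon that carries the pentyl chain, the most hindered contact in the molecule, and a β-alkyl alkynoate is a weak dienophile. A6 must be made by double enolisation of a 4-aryloxyacetoacetate whose activated methylene lies five atoms from the lactone carbonyl, so ring closure onto the lactone threatens at a more electrophilic carbonyl than in the chosen route.
- Comparison: the chosen route makes C5'–C6' by olefination in the open chain and closes the ring with a small stabilised carbanion and an intramolecular acylation.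

**Alternative 3: ring A carbons by aryne insertion into malonate.**
- Disconnection: ring A is cut at C4a–C4 and C8a–C1.
- Forward key step: fluoride-triggered release of the aryne from the silyl triflate A9, methyl 2,4-dimethoxy-5-[5-methoxy-3-{[(trifluoromethyl)sulfonyl]oxy}-2-(trimethylsilyl)phenoxy]-6-pentylbenzoate. Malonate 10 would add with its carbanion at the carbon meta to the aryloxy group, and the aryl anion would take up the acyl group, giving the homophthalate A8, methyl 5-[5-methoxy-2-(methoxycarbonyl)-3-(2-methoxy-2-oxoethyl)phenoxy]-2,4-dimethoxy-6-pentylbenzoate.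
- For: the oxygen substituent next to the aryne directs the regiochemistry reliably, the conditions are mild, and C1 and C4 are installed in one step. In regiocontrol of ring A it is at least as strong as the chosen route.
- Against: A9 already contains the finished ring B and the diaryl ether, so it again needs phenol A4 and an ether-forming step, plus the construction of the ortho-silyl triflate. A8 is not yet an isocoumarin: C3 and the pentyl chain must still be added by acylating the homophthalate methylene and cyclising with loss of one carboxyl, during which three different ester groups must be told apart. The end game again has to cleave three methyl ethers and an ester.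
- Comparison: the chosen route brings in C3, C4 and the pentyl chain with one Sonogashira coupling and needs no pre-built ring B.

Key step: step 6

Remark on the chemistry: the target has no stereocentre. Compounds 7, 11 and 12 form as racemates or diastereomer mixtures whose stereocentres are destroyed later. Enone 9 is drawn as the (3Z) isomer expected from the olefination; the (3E) isomer would serve equally in step 6. Compounds 1, 4, 6, 8 and 10 are taken as commercial.

## Route

Step 1
Reactants: 1 methyl 2,4,6-trihydroxybenzoate
Product: 2 methyl 2,6-dihydroxy-4-methoxybenzoate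
Conditions: MeI (1.05 equiv), K2CO3 (1.0 equiv), acetone, rt
Reagents that add atoms: iodomethane, CI
Why: Williamson O-methylation; the 4-hydroxyl is the most acidic and the only one not held in a hydrogen bond to the ester carbonyl, so one equivalent of base and alkylating agent should methylate it selectively.

Step 2
Reactants: 2 methyl 2,6-dihydroxy-4-methoxybenzoate
Product: 3 methyl 2-hydroxy-4-methoxy-6-{[(trifluoromethyl)sulfonyl]oxy}benzoate
Conditions: Tf2O (1.0 equiv), pyridine, CH2Cl2, −20 °C → 0 °C
Reagents that add atoms: trifluoromethanesulfonic anhydride, O=S(=O)(OS(=O)(=O)C(F)(F)F)C(F)(F)F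
Why: Phenol O-sulfonylation; the two hydroxyls are equivalent, and after the first triflation the ring is more electron-poor and the remaining hydroxyl is chelated to the ester, so the second triflation should be slower and one equivalent at low temperature should stop at 3.

Step 3
Reactants: 3 methyl 2-hydroxy-4-methoxy-6-{[(trifluoromethyl)sulfonyl]oxy}benzoate; 4 hept-1-yne
Product: 5 methyl 2-(hept-1-yn-1-yl)-6-hydroxy-4-methoxybenzoate
Conditions: PdCl2(PPh3)2 (5 mol %), CuI (10 mol %), Et3N, DMF, 60 °C
Reagents that add atoms: none
Why: Sonogashira coupling; zerovalent palladium inserts readily into the aryl triflate ortho to the ester, and the free phenol is meta to the new alkyne and cannot cyclise onto it.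

Step 4
Reactants: 5 methyl 2-(hept-1-yn-1-yl)-6-hydroxy-4-methoxybenzoate; 6 dimethyl (1-diazo-2-oxopropyl)phosphonate
Product: 7 dimethyl {1-[3-(hept-1-yn-1-yl)-5-methoxy-2-(methoxycarbonyl)phenoxy]-2-oxopropyl}phosphonate (racemic)
Conditions: Rh2(OAc)4 (2 mol %), toluene, 80 °C, slow addition of 6
Reagents that add atoms: none
Why: Rhodium-carbenoid O–H insertion of a phenol into an α-diazo-β-ketophosphonate; the electrophilic carbenoid is captured by the phenol oxygen and proton transfer in the oxonium ylide gives the ether without base, so the ortho ester is not attacked. The new stereocentre forms racemic and disappears in step 5.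

Step 5
Reactants: 7 dimethyl {1-[3-(hept-1-yn-1-yl)-5-methoxy-2-(methoxycarbonyl)phenoxy]-2-oxopropyl}phosphonate; 8 hexanal
Product: 9 methyl 2-(hept-1-yn-1-yl)-4-methoxy-6-{[(3Z)-2-oxonon-3-en-3-yl]oxy}benzoate
Conditions: LiCl, DBU, MeCN, 0 °C → rt
Reagents that add atoms: none
Why: Horner–Wadsworth–Emmons olefination under Masamune–Roush conditions, which tolerate the enolisable aldehyde; α-oxygenated phosphonates should give mainly the isomer with the alkyl chain trans to the acyl group, here (3Z). The phosphonate-stabilised anion is too weak a nucleophile to close on the ortho ester, and such a closure could not be driven by a final deprotonation.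

Step 6
Reactants: 9 methyl 2-(hept-1-yn-1-yl)-4-methoxy-6-{[(3Z)-2-oxonon-3-en-3-yl]oxy}benzoate; 10 dimethyl malonate
Product: 13 methyl 5-[3-(hept-1-yn-1-yl)-5-methoxy-2-(methoxycarbonyl)phenoxy]-2,4-dihydroxy-6-pentylbenzoate, via Michael adduct 11 (not isolated), via cyclohexanedione ester 12 (not isolated)
Conditions: NaOMe (1.1 equiv), MeOH, 65 °C; then MeCN, CuBr2 (2.1 equiv), 0 °C → rt
Reagents that add atoms: none
Why: Methoxide forms the malonate anion, which adds to the β-carbon of enone 9 (the carbon bearing the pentyl chain) to give 11 (bond C1'–C6'); proton exchange then lets the methyl-ketone enolate attack one of the two equivalent malonate ester groups in a 6-exo-trig Dieckmann closure (bond C2'–C3'), and deprotonation of the vinylogous acid 12 pulls both reversible steps forward. The closest known reaction is the Michael–Dieckmann condensation of malonate with non-3-en-2-one followed by oxidative aromatisation, the usual way to the olivetolate ring; the only change is the aryloxy group on the enone α-carbon. Regiochemistry needs no outside control: only the β-carbon is electrophilic and only the methyl group can reach an ester through a six-membered transition state, so the aryloxy carbon becomes C5' between C4' and C6'. The sp3 centres C1', C5' and C6' of 11 and 12 form as mixtures and are all erased on aromatisation, so no stereocontrol is needed and either alkene isomer of 9 serves. CuBr2 (a one-electron oxidant, two equivalents) brominates the enol of 12, and loss of HBr followed by enolisation gives the resorcylate 13. Three selectivities are needed. The C5' enolate must not close on the ring A ester; that ester is flanked by two ortho groups and deactivated by the para methoxy group, the attack would build a quaternary centre, and the first-formed C5' enolate is protonated at once by methanol. The aryloxide must not be expelled; it is α and not β to the carbonyl and a poor leaving group for 3-exo-tet attack by the malonate carbon. The oxidant must spare the alkynyl benzoate and C3'; CuBr2 is held at two equivalents and at or below room temperature, where bromocyclisation of alkynyl benzoates and bromination of phenols should be slow.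

Step 7
Reactants: 13 methyl 5-[3-(hept-1-yn-1-yl)-5-methoxy-2-(methoxycarbonyl)phenoxy]-2,4-dihydroxy-6-pentylbenzoate
Product: 14 methyl 2,4-dihydroxy-5-[(6-methoxy-1-oxo-3-pentyl-1H-isochromen-8-yl)oxy]-6-pentylbenzoate
Conditions: AuCl3 (5 mol %), MeCN/H2O, 50 °C
Reagents that add atoms: water, O
Why: π-Acid cycloisomerisation of a methyl 2-alkynylbenzoate; AuCl3 activates the alkyne, the ester carbonyl oxygen adds 6-endo-dig to the pentyl-bearing carbon, water takes the methyl group off the resulting 1-methoxyisochromenylium ion as methanol, and protodeauration gives the isocoumarin. Alkyl-substituted alkynes and ester nucleophiles favour the six-membered lactone, and the ring B ester has no alkyne within reach.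

Step 8
Reactants: 14 methyl 2,4-dihydroxy-5-[(6-methoxy-1-oxo-3-pentyl-1H-isochromen-8-yl)oxy]-6-pentylbenzoate
Product: 15 2,4-dihydroxy-5-[(6-hydroxy-1-oxo-3-pentyl-1H-isochromen-8-yl)oxy]-6-pentylbenzoic acid
Conditions: BBr3 (6 equiv), CH2Cl2, −78 °C → rt; then H2O, 0 °C
Reagents that add atoms: none
Why: Lewis-acid dealkylation by bromide attack at methyl (SN2); BBr3 cleaves the aryl methyl ether and, once the C2' hydroxyl is borylated and chelates the ester carbonyl, the methyl ester, while the diaryl ether and the enol lactone are inert to it. Cold aqueous work-up should release the β-resorcylic acid without the heat that causes decarboxylation.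

## Compound list

1 | methyl 2,4,6-trihydroxybenzoate | COC(=O)c1c(O)cc(O)cc1O | starting material
2 | methyl 2,6-dihydroxy-4-methoxybenzoate | COC(=O)c1c(O)cc(OC)cc1O | intermediate
3 | methyl 2-hydroxy-4-methoxy-6-{[(trifluoromethyl)sulfonyl]oxy}benzoate | COC(=O)c1c(O)cc(OC)cc1OS(=O)(=O)C(F)(F)F | intermediate
4 | hept-1-yne | CCCCCC#C | starting material
5 | methyl 2-(hept-1-yn-1-yl)-6-hydroxy-4-methoxybenzoate | CCCCCC#Cc1cc(OC)cc(O)c1C(=O)OC | intermediate
6 | dimethyl (1-diazo-2-oxopropyl)phosphonate | COP(=O)(OC)C(=[N+]=[N-])C(C)=O | starting material
7 | dimethyl {1-[3-(hept-1-yn-1-yl)-5-methoxy-2-(methoxycarbonyl)phenoxy]-2-oxopropyl}phosphonate (racemic) | CCCCCC#Cc1cc(OC)cc(OC(C(C)=O)P(=O)(OC)OC)c1C(=O)OC | intermediate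
8 | hexanal | CCCCCC=O | starting material
9 | methyl 2-(hept-1-yn-1-yl)-4-methoxy-6-{[(3Z)-2-oxonon-3-en-3-yl]oxy}benzoate | CCCCC/C=C(\Oc1cc(OC)cc(C#CCCCCC)c1C(=O)OC)C(C)=O | intermediate
10 | dimethyl malonate | COC(=O)CC(=O)OC | starting material
11 | dimethyl 2-{3-[3-(hept-1-yn-1-yl)-5-methoxy-2-(methoxycarbonyl)phenoxy]-2-oxononan-4-yl}propanedioate (diastereomer mixture) | CCCCCC(C(C(=O)OC)C(=O)OC)C(Oc1cc(OC)cc(C#CCCCCC)c1C(=O)OC)C(C)=O | intermediate (not isolated)
12 | methyl 5-[3-(hept-1-yn-1-yl)-5-methoxy-2-(methoxycarbonyl)phenoxy]-2,4-dioxo-6-pentylcyclohexane-1-carboxylate (diastereomer mixture, present as its enolate) | CCCCCC1C(C(=O)OC)C(=O)CC(=O)C1Oc1cc(OC)cc(C#CCCCCC)c1C(=O)OC | intermediate (not isolated)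
13 | methyl 5-[3-(hept-1-yn-1-yl)-5-methoxy-2-(methoxycarbonyl)phenoxy]-2,4-dihydroxy-6-pentylbenzoate | CCCCCC#Cc1cc(OC)cc(Oc2c(O)cc(O)c(C(=O)OC)c2CCCCC)c1C(=O)OC | intermediate
14 | methyl 2,4-dihydroxy-5-[(6-methoxy-1-oxo-3-pentyl-1H-isochromen-8-yl)oxy]-6-pentylbenzoate | CCCCCc1cc2cc(OC)cc(Oc3c(O)cc(O)c(C(=O)OC)c3CCCCC)c2c(=O)o1 | intermediate
15 | 2,4-dihydroxy-5-[(6-hydroxy-1-oxo-3-pentyl-1H-isochromen-8-yl)oxy]-6-pentylbenzoic acid | CCCCCc1cc2cc(O)cc(Oc3c(O)cc(O)c(C(=O)O)c3CCCCC)c2c(=O)o1 | target

## Step count and least certain steps

Total step count: 8. Longest linear sequence: 8 steps (1 → 15).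

**Step 6 (key step).**
- Most likely to go wrong: diversion of adduct 11 before the six-membered ring closes. The enolate at C5' can close on the ring A ester in a five-membered Claisen reaction, and loss of the acetyl group would then make this irreversible. The malonate carbanion can expel the aryloxide by three-membered ring closure. The conjugate addition itself may be slow, because the α-oxygen makes 9 a weaker acceptor than a plain enone.
- Fallback (sets out from 5, returns at 15): ring B is bought instead of built. Commercial methyl 2,4-dihydroxy-6-pentylbenzoate is methylated (MeI, K2CO3, DMF) to methyl 2,4-dimethoxy-6-pentylbenzoate F1. Iodination (N-iodosuccinimide, cat. CF3CO2H, MeCN) should go para to the 2-methoxy group, the site between the two methoxy groups being more hindered, and give methyl 5-iodo-2,4-dimethoxy-6-pentylbenzoate F2. Oxidation at iodine (mCPBA, TsOH·H2O, then 1,3,5-trimethoxybenzene) gives [4,6-dimethoxy-3-(methoxycarbonyl)-2-pentylphenyl](2,4,6-trimethoxyphenyl)iodonium 4-methylbenzenesulfonate F3. Metal-free O-arylation of phenol 5 with F3 (K2CO3, toluene, rt → 50 °C) tolerates two ortho substituents on each partner and transfers the less electron-rich aryl group. It would give methyl 5-[3-(hept-1-yn-1-yl)-5-methoxy-2-(methoxycarbonyl)phenoxy]-2,4-dimethoxy-6-pentylbenzoate F4. Closure with AuCl3 as in step 7 gives methyl 2,4-dimethoxy-5-[(6-methoxy-1-oxo-3-pentyl-1H-isochromen-8-yl)oxy]-6-pentylbenzoate F5, the same compound as A1. BBr3 then removes the three methyl ethers and the ester to reach 15.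

**Step 4.**
- Most likely to go wrong: slow capture of the carbenoid by a phenol oxygen that is tied up in a hydrogen bond to the ester, so that the carbenoid is consumed by the alkyne (cyclopropenation), by the ester carbonyl or by dimerisation.
- Fallback (sets out from 5, returns at 7): the ether bond is made by SN2 alkylation instead of insertion. Commercial dimethyl (2-oxopropyl)phosphonate is chlorinated (SO2Cl2, CH2Cl2) to dimethyl (1-chloro-2-oxopropyl)phosphonate F6. Phenol 5 is O-alkylated with F6 (K2CO3, acetone, rt → 50 °C), as phenols are with α-chloro-β-dicarbonyl compounds, to give 7.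

**Step 7.**
- Most likely to go wrong: loss of the catalyst through reduction of trivalent gold by the electron-rich resorcinol of ring B, or competing 5-exo closure to the alkylidene phthalide.
- Fallback (sets out from 13, returns at 14): the resorcinol is masked first. Acetylation (Ac2O, pyridine) gives methyl 2,4-bis(acetyloxy)-5-[3-(hept-1-yn-1-yl)-5-methoxy-2-(methoxycarbonyl)phenoxy]-6-pentylbenzoate F7. The same AuCl3 closure then gives methyl 2,4-bis(acetyloxy)-5-[(6-methoxy-1-oxo-3-pentyl-1H-isochromen-8-yl)oxy]-6-pentylbenzoate F8. Acid methanolysis of the aryl acetates (HCl, MeOH, rt), which the isocoumarin tolerates, gives 14.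

**Step 8.**
- Most likely to go wrong: incomplete cleavage of the hindered, chelated methyl ester, or decarboxylation of the freed β-resorcylic acid during a long reaction and acidic work-up.
- Fallback (sets out from 9, returns at 15): the ring B ester is changed to one that leaves easily. Step 6 is run with tert-butyl methyl malonate in place of 10; the Dieckmann closure should take the methyl ester, and the product is tert-butyl 5-[3-(hept-1-yn-1-yl)-5-methoxy-2-(methoxycarbonyl)phenoxy]-2,4-dihydroxy-6-pentylbenzoate F9. AuCl3 closure gives tert-butyl 2,4-dihydroxy-5-[(6-methoxy-1-oxo-3-pentyl-1H-isochromen-8-yl)oxy]-6-pentylbenzoate F10. BBr3 (−78 °C → rt) then removes the tert-butyl group at low temperature and the methyl ether on warming, and gives 15.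

## Further compounds

F1 | step 6 | methyl 2,4-dimethoxy-6-pentylbenzoate | CCCCCc1cc(OC)cc(OC)c1C(=O)OC
F2 | step 6 | methyl 5-iodo-2,4-dimethoxy-6-pentylbenzoate | CCCCCc1c(I)c(OC)cc(OC)c1C(=O)OC
F3 | step 6 | [4,6-dimethoxy-3-(methoxycarbonyl)-2-pentylphenyl](2,4,6-trimethoxyphenyl)iodonium 4-methylbenzenesulfonate | CCCCCc1c([I+]c2c(OC)cc(OC)cc2OC)c(OC)cc(OC)c1C(=O)OC.Cc1ccc(cc1)S(=O)(=O)[O-]
F4 | step 6 | methyl 5-[3-(hept-1-yn-1-yl)-5-methoxy-2-(methoxycarbonyl)phenoxy]-2,4-dimethoxy-6-pentylbenzoate | CCCCCC#Cc1cc(OC)cc(Oc2c(OC)cc(OC)c(C(=O)OC)c2CCCCC)c1C(=O)OC
F5 | step 6 | methyl 2,4-dimethoxy-5-[(6-methoxy-1-oxo-3-pentyl-1H-isochromen-8-yl)oxy]-6-pentylbenzoate | CCCCCc1cc2cc(OC)cc(Oc3c(OC)cc(OC)c(C(=O)OC)c3CCCCC)c2c(=O)o1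
F6 | step 4 | dimethyl (1-chloro-2-oxopropyl)phosphonate (racemic) | COP(=O)(OC)C(Cl)C(C)=O
F7 | step 7 | methyl 2,4-bis(acetyloxy)-5-[3-(hept-1-yn-1-yl)-5-methoxy-2-(methoxycarbonyl)phenoxy]-6-pentylbenzoate | CCCCCC#Cc1cc(OC)cc(Oc2c(OC(C)=O)cc(OC(C)=O)c(C(=O)OC)c2CCCCC)c1C(=O)OC
F8 | step 7 | methyl 2,4-bis(acetyloxy)-5-[(6-methoxy-1-oxo-3-pentyl-1H-isochromen-8-yl)oxy]-6-pentylbenzoate | CCCCCc1cc2cc(OC)cc(Oc3c(OC(C)=O)cc(OC(C)=O)c(C(=O)OC)c3CCCCC)c2c(=O)o1
F9 | step 8 | tert-butyl 5-[3-(hept-1-yn-1-yl)-5-methoxy-2-(methoxycarbonyl)phenoxy]-2,4-dihydroxy-6-pentylbenzoate | CCCCCC#Cc1cc(OC)cc(Oc2c(O)cc(O)c(C(=O)OC(C)(C)C)c2CCCCC)c1C(=O)OC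
F10 | step 8 | tert-butyl 2,4-dihydroxy-5-[(6-methoxy-1-oxo-3-pentyl-1H-isochromen-8-yl)oxy]-6-pentylbenzoate | CCCCCc1cc2cc(OC)cc(Oc3c(O)cc(O)c(C(=O)OC(C)(C)C)c3CCCCC)c2c(=O)o1
A1 | alternative 1 | methyl 2,4-dimethoxy-5-[(6-methoxy-1-oxo-3-pentyl-1H-isochromen-8-yl)oxy]-6-pentylbenzoate | CCCCCc1cc2cc(OC)cc(Oc3c(OC)cc(OC)c(C(=O)OC)c3CCCCC)c2c(=O)o1
A2 | alternative 1 | methyl 5-[(2,5-dioxo-7-pentyl-2H,5H-pyrano[4,3-b]pyran-4-yl)oxy]-2,4-dimethoxy-6-pentylbenzoate | CCCCCc1cc2oc(=O)cc(Oc3c(OC)cc(OC)c(C(=O)OC)c3CCCCC)c2c(=O)o1
A3 | alternative 1 | 1,1-dimethoxyethene | C=C(OC)OC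
A4 | alternative 1 | methyl 5-hydroxy-2,4-dimethoxy-6-pentylbenzoate | CCCCCc1c(O)c(OC)cc(OC)c1C(=O)OC
A5 | alternative 2 | methyl 2,4-dihydroxy-5-[(6-methoxy-1-oxo-3-pentyl-1H-isochromen-8-yl)oxy]-6-pentylbenzoate | CCCCCc1cc2cc(OC)cc(Oc3c(O)cc(O)c(C(=O)OC)c3CCCCC)c2c(=O)o1
A6 | alternative 2 | 8-{[4-methoxy-2,4-bis(trimethylsilyloxy)buta-1,3-dien-1-yl]oxy}-6-methoxy-3-pentyl-1H-isochromen-1-one | CCCCCc1cc2cc(OC)cc(OC=C(O[Si](C)(C)C)C=C(OC)O[Si](C)(C)C)c2c(=O)o1
A7 | alternative 2 | methyl oct-2-ynoate | CCCCCC#CC(=O)OC
A8 | alternative 3 | methyl 5-[5-methoxy-2-(methoxycarbonyl)-3-(2-methoxy-2-oxoethyl)phenoxy]-2,4-dimethoxy-6-pentylbenzoate | COC(=O)Cc1cc(OC)cc(Oc2c(OC)cc(OC)c(C(=O)OC)c2CCCCC)c1C(=O)OC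
A9 | alternative 3 | methyl 2,4-dimethoxy-5-[5-methoxy-3-{[(trifluoromethyl)sulfonyl]oxy}-2-(trimethylsilyl)phenoxy]-6-pentylbenzoate | COc1cc(OS(=O)(=O)C(F)(F)F)c([Si](C)(C)C)c(Oc2c(OC)cc(OC)c(C(=O)OC)c2CCCCC)c1
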